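4 questions stand on the south flask, and we answer them with one count, so this note is for whoever takes the bench.

the same everywhere: substrate 0.010 M
- south: partner 0.012 M; the very flask that is asked about, followed so far
- flask: partner 0.0120 M; time 4.0 h

south run (percent of the substrate charged)

| time / h | target / % | substrate / % |
|---|---|---|
| 0.333 | 11.2 | 6.6 |
| 1.00 | 38.1 | 0.8 |
| 2.00 | 42.8 | 0 |
| 3.00 | 38.9 | 0 |
| 4.00 | 32.4 | 0 |

(scatter of a reading: 0.5 percentage points)

- target, in percent of the substrate first charged, at 4.0 h
- the remedy with the largest gain of target, or "none" below 2 percentage points (elm / oak / larch / birch / none)
- target present, with what was taken out counted in, in percent of the substrate first charged, after elm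
- target present, with what was taken out counted in, in percent of the substrate first charged, after oak

- elm: at 4.0 h add substrate, 50.0 % of the amount charged, then wait 8.0 h
- oak: at 4.0 h add partner, 50.0 % of the amount charged, then wait 8.0 h
- larch: change nothing and wait 8.0 h more
- birch: at 4.0 h take out 90 % of the target then present, then wait 8.0 h

- removed target is counted in
- the numbers in the tables scatter by 0.5 percentage points (one standard deviation)
- additions bring no volume worth counting

In the south flask the substrate reads 0 % at 2.00 h, while the target has gone from 42.8 % to 32.4 % at 4.00 h, and that last reading, with its scatter of 0.5 percentage points, is our answer to what the flask holds now. The last two target readings give 3.79 h, which we call the net half-life of target, an apparent first-order half-life: the time in which the target reading halves, with whatever still feeds it counted in. The wait of 8.0 h is 2.11 such half-lives, so by our count the target keeps 23.2 %, and whoever comes back to the south flask finds about 7.52 %; we set oak and elm near that figure and would not add to the flask. Taking out 90 % of the south flask's target banks 29.2 % and leaves 3.24 % in the flask, but the net half-life has the feed counted in and the removal leaves the feed untouched, so we do not run that remainder down by it. Birch gains what the remainder ends above its starting 3.24 %, so a gain of 2 points asks it to end that far above, and since the readings do not show that it will, we choose none, as a judgement and not as a result of the count.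

The forecast gives 32.5 % (31.5 % to 33.5 %), 10 % (6.5 % to 20 %) after elm and 6.5 % (2 % to 11 %) after oak, and it chooses birch, in its words “Birch wins”, where we choose none.

The south flask gives 31.9 %, 5.48 % after elm and 4.55 % after oak, and the choice is none, since birch gains −0.19 points.

    substrate → open intermediate (k = 0.00230 s⁻¹)
    partner → second intermediate (k = 0.00150 s⁻¹)
    open intermediate + second intermediate → target (k = 0.0240 M⁻¹ s⁻¹)
    2 second intermediate → homo product (k = 0.00180 M⁻¹ s⁻¹)
    target → over-reaction product (k = 9.70 × 10⁻⁵ s⁻¹)

Our 3.79 h is longer than the 2.0 h of the target step alone, and at 4.00 h the south flask makes target at 0.393 of the rate at which it uses it. The neighbour flask is charged with 0.017 M of substrate, other charges as in the recipe. The same count over 4.0 h keeps 48.1 % of its 62.6 % turned into target and over-reaction product, which comes to 30.1 %, and that neighbour flask holds 23.4 % of target.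

All runs stem from a simulated flask from invented constants, noise included.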